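(All runs come from a simulation for an exercise, and the scatter is random.)

Summer is read at 25 min, and the reckoning here counts how many lifetimes of the intermediate fit into that time.

| setting | blue | summer | autumn | winter |
|---|---|---|---|---|
| substrate | 0.042 M | 0.042 M | 0.042 M | 0.042 M |
| partner | 0.13 M | 0.0630 M | 0.0630 M | 0.0630 M |
| free catalyst | 8.4 mM | 8.4 mM | 8.4 mM | 8.4 mM |
| second catalyst | 2.1 mM | 2.1 mM | 2.1 mM | 2.1 mM |
| temperature | 50 °C | 50 °C | 90 °C | 70 °C |
| remark | run made earlier |  |  |  |
| time |  | 25 min | 25 min | 25 min |

blue run (percent of the substrate charged)

| time / min | target / % | substrate / % |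
|---|---|---|
| 0.333 | 0.4 | 93.4 |
| 0.833 | 0.8 | 83.4 |
| 1.50 | 2.5 | 72.9 |
| 2.50 | 5.0 | 59.0 |

(scatter of a reading: 0.3 percentage points)

- the numbers in the tables scatter by 0.3 percentage points (one standard deviation)
- reactions considered so far: 2 partner -> homo dimer; substrate + free catalyst <-> free catalyst + intermediate; partner + second catalyst + intermediate -> second catalyst + target; substrate + partner -> uncatalysed product; 2 free catalyst <-> resting dimer
- the earlier runs do not show what temperature does; that part of a forecast is a guess

1. the flask with the highest amount of target, in percent of the substrate charged ("all alike" if they lie within 1.5 percentage points) (summer / autumn / winter / all alike)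
2. final target, as a percentage of the substrate charged, in summer
3. final target, as a percentage of the substrate charged, in autumn
4. final target, as a percentage of the substrate charged, in winter

In the blue run at 2.50 min, substrate stands at 59.0% and target at 5.0%. Taking uncatalysed product as small, the remainder, 36.0%, is counted as intermediate. That pool rose roughly in a straight line, so its mean was about half its last value. Target gained per minute over mean intermediate gives k′ = 0.111 min⁻¹, a pseudo-first-order constant read from scattered readings.

The step consumes partner and needs second catalyst, so k′ is taken as proportional to both. For summer this gives 1.35. That is N, the number of intermediate lifetimes in the reading time: k′ scaled by the flask's partner and second catalyst against blue's, times the time.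

The fraction of a pool left after N lifetimes is e^(−N), here 25.9%, so summer's target reckons at 74.0% with partner held at its charge and the substrate charge counted as intermediate from the start. One number is not enough, however. Summer's partner stands at 1.50 equivalents, and full conversion of substrate, one partner for each, brings it down to 33.3% of its charge. Taking the mean of those two partner levels lowers N to 0.897, and target to 59.2%, the reckoning made here. Blue shows nothing of temperature, so N gives nothing for autumn or winter.

The forecast gives 45% for summer, 68% for autumn and 72% for winter, below this reckoning for summer. It names winter: “Winter therefore narrowly leads autumn, with low confidence”.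

The flasks give 42.9% in summer, 48.3% in autumn and 53.1% in winter, so winter leads.

    2 partner → homo dimer (k = 0.0446 L mol⁻¹ s⁻¹, Ea = 59.0 kJ mol⁻¹)
    substrate + free catalyst ⇌ free catalyst + intermediate (K = 1.71, k = 13.0 L mol⁻¹ s⁻¹, Ea = 61.0 kJ mol⁻¹, ΔH = −28.0 kJ mol⁻¹)
    partner + second catalyst + intermediate → second catalyst + target (k = 41.3 L² mol⁻² s⁻¹, Ea = 39.0 kJ mol⁻¹)
    substrate + partner → uncatalysed product (k = 0.0451 L mol⁻¹ s⁻¹, Ea = 58.0 kJ mol⁻¹)
    2 free catalyst ⇌ resting dimer, settled at all times (K = 220 L mol⁻¹, ΔH = −9.00 kJ mol⁻¹)
    (constants at 90 °C)

The forecast stands 20 percentage points above autumn, where at 25.0 min partner is down to 3.21% of its charge and homo dimer, at 0.0165 M, holds 52.3% of that charge. Summer's 42.9% of target corresponds to 0.561 lifetimes, a ratio of 0.417 to N. A neighbour of summer has second catalyst at 5.3 × 10⁻⁴ M, a quarter of summer's, so N there is 0.340. With the same ratio, target reckons at 13.2%; the neighbour gives 15.8%.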